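## Structural features

The target is a 10βH-eremophilane, a cis-fused decalin whose O3 is acylated by (2E,5R)-5-(angeloyloxy)hex-2-enoic acid. Numbering used throughout: ring A = C1–C5 and C10, ring B = C5–C10, C14 and C15 = methyls on C5 and C4, C11–C13 = isopropenyl on C7. Four contiguous stereocentres, C3 (α-O), C4 (β-Me), quaternary C5 (β-Me) and C10 (β-H), form one block; ring B adds C7 (β-isopropenyl) and C9 (β-OH) on either side of the C8 ketone, and the side chain holds one more centre (5R). In the chair–chair conformer with C15 equatorial and C14 axial on ring A, the 3α-oxygen, the 7β-isopropenyl group and the 9β-hydroxyl are all equatorial, so C7 and C9 carry their relaxed configurations. Fragile groups: the 7-isopropenyl-8-ketone is β,γ-unsaturated and slips into conjugation (7(11)-ene) with acid or base, C7 and C9 are epimerisable, the α-ketol can transpose, the angelate isomerises to the tiglate, and the enoate is a Michael acceptor. The real difficulty is the quaternary C5 with cis-vicinal methyls at C4/C5 inside a cis ring fusion, in one absolute sense. The key step exploits the fact that C5 lies para to the C8 carbonyl in ring B: ring B can be written as a 4-methyl-4-alkylcyclohexa-2,5-dienone in which C5 is not stereogenic and the arms C6=C7 and C10=C9 are diastereotopic, so one C1–C10 bond closes ring A, sets the cis fusion and makes C5 stereogenic. In any chair-like closure of ring A onto the flat dienone, C14 is anti to the forming bond and therefore equatorial on the new ring, while the spectator arm is axial. Cis C14/C15 therefore needs an axial C4 methyl, and an equatorial C3 oxygen is then β; this dictates a 3,4-anti (3β) precursor and a later inversion at C3.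

## Logic of the disconnections

36 ⇒ 35. Cut: the O–Si bond at O9. The C9 hydroxyl must stay masked while C3 is acylated, and a silyl ether next to a ketone comes off with buffered fluoride without touching the esters. Gain: the last step is a mild unmasking. Demand: no base strong enough to move the C11=C12 bond into conjugation.

35 ⇒ 28 + 34. Cut: the C3–O(acyl) bond, with inversion at C3. The key step needs the C3 oxygen β and the target has it α, so forming the ester by substitution at C3 repairs the centre and joins the two halves at once. Gain: convergence. Demand: substitution must beat elimination at an axial, hindered carbinol, and O9 must be blocked.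

34 ⇒ 32 + 33, and 32 ⇒ 29 + 30. Cuts: the C2′=C3′ double bond (cross-metathesis) and the angelate C–O bond. The 5R centre is bought in 30 and the E-enoic acid arrives free. Demand: no Z→E isomerisation of the angelate and E-selective metathesis.

28 ⇒ 27 ⇒ 25 ⇒ 23 + 24 ⇒ 22. Cuts: O3–Si (selective), the C6–H/C7–H pair (conjugate reduction), C7–C11 (cross-coupling) and C7–I. The C6=C7 enone left by the key step marks C7 without regiochemical doubt, and the isopropenyl group enters intact. Demand: kinetic α-protonation at C7 from the α-face; the β,γ-enone is never equilibrated.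

22 ⇒ 19. Cut: C9–O. In 19 only C9 can enolise (C5 is quaternary), so oxygenation is regiospecific before C7 acquires its acidic hydrogen. Demand: β-face attack, which the convex face of the cis-decalin should give.

19 ⇒ 18. Cut: C1–C10 (key step). This removes ring A, the ring fusion and the stereogenicity of C5, leaving a dienone with a mirror plane through C5 and C8 and only the two side-chain centres. Gain: bicyclic with four contiguous centres becomes monocyclic with two. Demand: the radical must choose one of two diastereotopic arms. The chain is therefore 3,4-anti (3β-silyloxy), so that the silyloxy group is equatorial in the chair that has the C4 methyl axial. A 3,4-syn (3α) chain would pass through an all-equatorial chair onto the other arm and end in the trans-4,5-dimethyl series.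

18 ⇒ 17 ⇒ 16 ⇒ 14. Cuts: C1–I, O1–CH2Ar, and two C–H bonds (dehydrogenation). Iodide and dienone are made late because both are reactive. A 4-methoxybenzyl ether can be removed oxidatively beside a dienone, where hydrogenolysis could not be used. Demand: α′-selective enolisation of 14.

14 ⇒ 10 + 11. Cuts: C5–C6 and C9=C10 (Michael addition, aldol condensation). This is the standard construction of a 4,4-disubstituted cyclohexenone from an α-branched aldehyde, whose α-centre need not be controlled. Demand: enamine alkylation next to a branched carbon.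

10 ⇒ 9 ⇒ 7 ⇒ 6. Functional-group changes only (CHO ⇐ CH2OH ⇐ C=CH2; O–Si). The 1,1-disubstituted alkene of 6 is a latent α-methyl aldehyde.

6 ⇒ 3 + 4, and 3 ⇒ 1. Cuts: C3–C4 (allylboration) and B–CH2 (one-carbon homologation). Both side-chain stereocentres come from one catalyst-controlled addition to an achiral aldehyde. Demand: geometrically pure E-allylboronate (anti) and Re-face attack (3S).

## Other disconnections considered

Alternative 1: The cut is C5–C6 of ring B, with a C3–C8 bond drawn in the retron, so that ring B is folded back onto a bicyclo[2.2.2]octene. Forward, the potassium alkoxide of vinyl carbinol A1 undergoes an anionic oxy-Cope shift to the enolate of cis-decalone A2.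
- In its favour: the shift is concerted and suprafacial, so the cis fusion and the quaternary C5 follow from the geometry of A1. On relative control at C5/C10 this is better than the arm selection of the chosen plan. A2 also arrives with the C8 ketone and a masked C9 carbonyl, equal or better for the oxygen pattern of ring B. Hydroboration of its C3=C4 bond from the face opposite C14 would give 3α-OH and 4β-Me directly, which the chosen plan reaches only after an inversion.
- Against it here: A2 has none of the centres C3, C4 and C7. It is racemic unless the cycloaddition that builds the bicycle is made asymmetric. The isopropenyl group must still be attached at C7, and the C8/C9 dicarbonyl differentiated.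
- Comparison: the mechanism of the key step is more secure. Step count would be similar. The chosen plan is ahead on absolute configuration (one catalytic step) and on carrying C3 and C4 into the ring closure.

Alternative 2: The cuts are C1–C2 and C5–C10. Forward, trienone A3 undergoes an intramolecular Diels–Alder reaction, the vinyl ketone adding across the silyloxydiene to give A4.
- In its favour: two rings, two bonds and the quaternary C5 in one step, which is better in step economy for the skeleton. The C7 centre with its isopropenyl group comes from the chiral pool and never has to be made by kinetic protonation, again better than the chosen plan. The enol ether at C3/C4 is a handle for both remaining centres.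
- Against it here: the diene terminus C5 is fully substituted, so reactivity is low. The cis fusion and the sense at C5/C10 depend on endo/exo and facial control by the remote C7 centre. A4 has its carbonyl at C9, not C8, so a 1,2-transposition is needed. C4 (protonation) and C3 (reduction of a 3-ketone hindered on its β-face by C14, which should give the 3β-alcohol) would again need correction. The terpene-derived chain does not map directly onto C5–C9 and must be rebuilt.
- Comparison: it is more convergent. Its stereochemical outcome at the key step is at least as uncertain as in the chosen plan, and the ring-B oxidation pattern is further from the target.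

Alternative 3: The cut is C7–C8. Forward, Me2AlCl activates the aldehyde of A5, and a carbonyl-ene reaction with the prenyl group closes ring B to A6.
- In its favour: the isopropenyl group is created in its final, non-conjugated form together with the C7 centre through a chair transition state. This is better than the iodination/coupling/reduction/protonation sequence of the chosen plan.
- Against it here: A5 already contains the whole block C3–C4–C5–C10 on a monocyclic ring, so the problem of the quaternary C5 with cis methyls is only moved. The 8α-alcohol must then be oxidised and C9 hydroxylated in the presence of the labile β,γ-unsaturated ketone, where enolisation toward C9 competes with the more acidic C7–H. The chosen plan avoids this by oxygenating C9 first.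
- Comparison: the ring closure itself is the equal of the chosen key step in reliability, but the route would be longer overall.

Key step: step 10

Remark on the chemistry: 1, 4 and 24 are treated as catalogue compounds (1 is otherwise one step from but-2-yne and pinacolborane). The carbon that becomes C5 is carried as both epimers from step 4 to step 6 and loses its stereogenicity in step 7. TBS = tert-butyldimethylsilyl, TIPS = triisopropylsilyl, PMB = 4-methoxybenzyl.

## Steps

Step 1
Reactants: 1 2-[(Z)-but-2-en-2-yl]-4,4,5,5-tetramethyl-1,3,2-dioxaborolane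
Product: 3 2-[(E)-2-methylbut-2-en-1-yl]-4,4,5,5-tetramethyl-1,3,2-dioxaborolane, via boron ate complex 2 (not isolated)
Conditions: BrCH2Cl, n-BuLi, THF, −78 → 25 °C
Reagents that add atoms: bromochloromethane, ClCBr
Why: Matteson homologation: ClCH2Li made in the flask adds to boron and the alkenyl group migrates to carbon with loss of chloride and retention of the double-bond geometry, which gives the E-allylboronate needed for anti addition.

Step 2
Reactants: 3 2-[(E)-2-methylbut-2-en-1-yl]-4,4,5,5-tetramethyl-1,3,2-dioxaborolane; 4 3-[(4-methoxybenzyl)oxy]propanal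
Product: 6 (3S,4R)-1-[(4-methoxybenzyl)oxy]-4,5-dimethylhex-5-en-3-ol, via pinacol borate ester 5 (not isolated)
Conditions: (R)-3,3′-bis(2,4,6-triisopropylphenyl)-1,1′-binaphthyl-2,2′-diyl hydrogen phosphate [(R)-TRIP] (5 mol %), 4 Å MS, toluene, −30 °C; aqueous work-up
Reagents that add atoms: none
Why: Chiral phosphoric acid-catalysed allylboration through a closed chair transition state: the E-boronate places C3–OH and C4–Me anti, and the (R)-catalyst should direct attack to the Re face of the aldehyde (3S), so both side-chain stereocentres are set here.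

Step 3
Reactants: 6 (3S,4R)-1-[(4-methoxybenzyl)oxy]-4,5-dimethylhex-5-en-3-ol
Product: 7 tert-butyl{[(3S,4R)-1-[(4-methoxybenzyl)oxy]-4,5-dimethylhex-5-en-3-yl]oxy}dimethylsilane
Conditions: t-BuMe2SiOTf, 2,6-lutidine, CH2Cl2, 0 °C
Reagents that add atoms: tert-butyldimethylsilyl triflate, CC(C)(C)[Si](C)(C)OS(=O)(=O)C(F)(F)F
Why: Silylation of a hindered secondary alcohol with the silyl triflate; a silyl ether is chosen for O3 because it offers no weak C–H bond to the later C1 radical.

Step 4
Reactants: 7 tert-butyl{[(3S,4R)-1-[(4-methoxybenzyl)oxy]-4,5-dimethylhex-5-en-3-yl]oxy}dimethylsilane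
Product: 9 (2RS,3R,4S)-4-(tert-butyldimethylsilyloxy)-6-[(4-methoxybenzyl)oxy]-2,3-dimethylhexan-1-ol, via B-alkyl-9-BBN adduct 8 (not isolated)
Conditions: 9-BBN, THF, 25 → 50 °C; then NaOH, H2O2, 0 °C
Reagents that add atoms: hydrogen peroxide, OO
Why: Anti-Markovnikov hydroboration–oxidation of the 1,1-disubstituted alkene; the new methyl-bearing centre is formed as a mixture, which is harmless because it becomes the quaternary C5.

Step 5
Reactants: 9 (2RS,3R,4S)-4-(tert-butyldimethylsilyloxy)-6-[(4-methoxybenzyl)oxy]-2,3-dimethylhexan-1-ol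
Product: 10 (2RS,3R,4S)-4-(tert-butyldimethylsilyloxy)-6-[(4-methoxybenzyl)oxy]-2,3-dimethylhexanal
Conditions: PhI(OAc)2, TEMPO (10 mol %), CH2Cl2, 25 °C
Reagents that add atoms: none
Why: Oxoammonium-mediated oxidation of the primary alcohol stops at the aldehyde and leaves the PMB and silyl ethers alone.

Step 6
Reactants: 10 (2RS,3R,4S)-4-(tert-butyldimethylsilyloxy)-6-[(4-methoxybenzyl)oxy]-2,3-dimethylhexanal; 11 methyl vinyl ketone
Product: 14 4-[(2R,3S)-3-(tert-butyldimethylsilyloxy)-5-[(4-methoxybenzyl)oxy]pentan-2-yl]-4-methylcyclohex-2-en-1-one (both epimers at the ring carbon), via enamine 12 (not isolated), via keto aldehyde 13 (not isolated)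
Conditions: pyrrolidine, 4 Å MS, toluene, 25 °C; then 11, 25 → 60 °C; then AcOH/NaOAc/H2O, 80 °C
Reagents that add atoms: none
Why: Stork enamine Michael addition to 11 creates the quaternary carbon; hydrolysis and intramolecular aldol condensation close the cyclohexenone (Robinson-type annulation). The ring stereocentre is uncontrolled and is erased in step 7.

Step 7
Reactants: 14 4-[(2R,3S)-3-(tert-butyldimethylsilyloxy)-5-[(4-methoxybenzyl)oxy]pentan-2-yl]-4-methylcyclohex-2-en-1-one
Product: 16 4-[(2R,3S)-3-(tert-butyldimethylsilyloxy)-5-[(4-methoxybenzyl)oxy]pentan-2-yl]-4-methylcyclohexa-2,5-dien-1-one, via trimethylsilyl dienol ether 15 (not isolated)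
Conditions: LiN(iPr)2, Me3SiCl, THF, −78 °C; then Pd(OAc)2 (10 mol %), O2 (1 atm), DMSO, 25 °C
Reagents that add atoms: none
Why: Saegusa–Ito oxidation: kinetic deprotonation can only occur at the α′-CH2, and palladium-mediated dehydrosilylation of the dienol ether gives the cross-conjugated dienone, in which the ring carbon bearing the chain is no longer stereogenic.

Step 8
Reactants: 16 4-[(2R,3S)-3-(tert-butyldimethylsilyloxy)-5-[(4-methoxybenzyl)oxy]pentan-2-yl]-4-methylcyclohexa-2,5-dien-1-one
Product: 17 4-[(2R,3S)-3-(tert-butyldimethylsilyloxy)-5-hydroxypentan-2-yl]-4-methylcyclohexa-2,5-dien-1-one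
Conditions: DDQ, CH2Cl2/pH 7 buffer, 0 °C
Reagents that add atoms: none
Why: Oxidative cleavage of the PMB ether; the electron-poor dienone and the silyl ether are inert, whereas hydrogenolysis of a benzyl ether would reduce the dienone.

Step 9
Reactants: 17 4-[(2R,3S)-3-(tert-butyldimethylsilyloxy)-5-hydroxypentan-2-yl]-4-methylcyclohexa-2,5-dien-1-one
Product: 18 4-[(2R,3S)-3-(tert-butyldimethylsilyloxy)-5-iodopentan-2-yl]-4-methylcyclohexa-2,5-dien-1-one
Conditions: I2, PPh3, imidazole, CH2Cl2, 0 °C
Reagents that add atoms: iodine, II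
Why: Appel iodination of the primary alcohol under neutral conditions gives the radical precursor.

Step 10
Reactants: 18 4-[(2R,3S)-3-(tert-butyldimethylsilyloxy)-5-iodopentan-2-yl]-4-methylcyclohexa-2,5-dien-1-one
Product: 19 (4aR,5R,6S,8aR)-6-(tert-butyldimethylsilyloxy)-4a,5-dimethyl-4a,5,6,7,8,8a-hexahydronaphthalen-2(1H)-one (cis-fused; 3β-silyloxy, 4β-Me, 5β-Me, 10β-H)
Conditions: (Me3Si)3SiH, Et3B, air, toluene (0.01 M), −20 → 0 °C
Reagents that add atoms: none
Why: The silyl radical abstracts iodine, the primary C1 radical adds to C10, the β-carbon of one enone arm, and the α-keto radical takes hydrogen from the silane; this is radical conjugate cyclisation onto a 4,4-disubstituted cyclohexa-2,5-dienone with diastereotopic group selection, a known reaction type. Ring A closes in the 6-exo-trig mode through a chair-like transition state. C10 is controlled by the tether, which leaves C5 on the face opposite C14, so the bond can form only there and H10 ends cis to C14 (cis fusion). C5 is controlled by the choice of arm: the new bond is roughly perpendicular to the dienone plane, so the spectator arm is axial and C14 equatorial on the nascent ring, and the required cis C14/C15 relation means the C4 methyl is axial, which next to the quaternary C5 costs about one extra gauche contact. The competing chair onto the other arm has the C4 methyl equatorial but forces the silyloxy group axial, 1,3-diaxial to the spectator arm. The step therefore needs arm selectivity, and the equatorial preference of the 3β-silyloxy group secures it; a 3α-epimer would be steered to the wrong arm. Low temperature and a slow hydrogen donor at high dilution protect the selectivity and suppress simple reduction of the iodide.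

Step 11
Reactants: 19 (4aR,5R,6S,8aR)-6-(tert-butyldimethylsilyloxy)-4a,5-dimethyl-4a,5,6,7,8,8a-hexahydronaphthalen-2(1H)-one
Product: 22 3β-(tert-butyldimethylsilyloxy)-9β-(triisopropylsilyloxy)-10βH-11,12,13-trinoreremophil-6-en-8-one, via silyl dienol ether 20 (not isolated), via silyloxy oxirane 21 (not isolated)
Conditions: iPr3SiOTf, Et3N, CH2Cl2, 0 °C; then dimethyldioxirane, acetone, −78 → 0 °C
Reagents that add atoms: triisopropylsilyl triflate, CC(C)[Si](OS(=O)(=O)C(F)(F)F)(C(C)C)C(C)C; dimethyldioxirane, CC1(C)OO1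
Why: Rubottom oxidation: enolisation can go only toward C9, the dioxirane attacks the electron-rich C8=C9 bond on the convex β-face (ring A hangs from the α-bonds C5–C4 and C10–C1), and the oxirane opens with silyl shift to the α-silyloxy enone. This sets 9β-O and protects it in the same operation.

Step 12
Reactants: 22 3β-(tert-butyldimethylsilyloxy)-9β-(triisopropylsilyloxy)-10βH-11,12,13-trinoreremophil-6-en-8-one
Product: 23 7-iodo-3β-(tert-butyldimethylsilyloxy)-9β-(triisopropylsilyloxy)-10βH-11,12,13-trinoreremophil-6-en-8-one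
Conditions: I2, pyridine, CH2Cl2, 25 °C
Reagents that add atoms: iodine, II
Why: Pyridine-mediated α-iodination of the enone (conjugate addition, iodination of the enolate, elimination); C7 is the only position that can react.

Step 13
Reactants: 23 7-iodo-3β-(tert-butyldimethylsilyloxy)-9β-(triisopropylsilyloxy)-10βH-11,12,13-trinoreremophil-6-en-8-one; 24 4,4,5,5-tetramethyl-2-(prop-1-en-2-yl)-1,3,2-dioxaborolane
Product: 25 3β-(tert-butyldimethylsilyloxy)-9β-(triisopropylsilyloxy)-10βH-eremophila-6,11-dien-8-one
Conditions: Pd(dppf)Cl2 (5 mol %), K3PO4, dioxane/H2O, 40 °C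
Reagents that add atoms: none
Why: Suzuki–Miyaura coupling of an α-iodo enone with an alkenylboronate under mild base installs the isopropenyl group at C7.

Step 14
Reactants: 25 3β-(tert-butyldimethylsilyloxy)-9β-(triisopropylsilyloxy)-10βH-eremophila-6,11-dien-8-one
Product: 27 3β-(tert-butyldimethylsilyloxy)-9β-(triisopropylsilyloxy)-7αH,10βH-eremophil-11-en-8-one, via lithium dienolate 26 (not isolated)
Conditions: LiBH(s-Bu)3, THF, −78 °C; then AcOH, THF, −78 °C
Reagents that add atoms: none
Why: Conjugate reduction: the hindered hydride adds to C6, and kinetic protonation of the cross-conjugated dienolate occurs at the α-carbon C7, which keeps the isopropenyl group out of conjugation. Axial protonation from the α-face (ring B held by the equatorial 9β-silyloxy group) should place the isopropenyl group equatorial and β.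

Step 15
Reactants: 27 3β-(tert-butyldimethylsilyloxy)-9β-(triisopropylsilyloxy)-7αH,10βH-eremophil-11-en-8-one
Product: 28 3β-hydroxy-9β-(triisopropylsilyloxy)-7αH,10βH-eremophil-11-en-8-one
Conditions: HF·pyridine, pyridine, THF, 0 → 25 °C
Reagents that add atoms: none
Why: Chemoselective desilylation: under acidic fluoride the bulkier triisopropylsilyl ether on the oxygen deactivated by the adjacent ketone should survive while the tert-butyldimethylsilyl ether at C3 is cleaved.

Step 16
Reactants: 29 angelic acid; 30 (R)-pent-4-en-2-ol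
Product: 32 (R)-pent-4-en-2-yl (Z)-2-methylbut-2-enoate, via mixed anhydride 31 (not isolated)
Conditions: 2,4,6-trichlorobenzoyl chloride, Et3N, toluene, 25 °C; then 30, toluene, 80 °C
Reagents that add atoms: none
Why: Yamaguchi esterification through the mixed anhydride without a nucleophilic pyridine catalyst, which should avoid Z→E isomerisation of the angelate; the carbinol centre is not touched.

Step 17
Reactants: 32 (R)-pent-4-en-2-yl (Z)-2-methylbut-2-enoate; 33 acrylic acid
Product: 34 (2E,5R)-5-{[(Z)-2-methylbut-2-enoyl]oxy}hex-2-enoic acid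
Conditions: 33 (3 equiv), second-generation Hoveyda–Grubbs catalyst RuCl2(H2IMes)(=CH–C6H4-2-OiPr) (5 mol %), CH2Cl2, 40 °C
Reagents that add atoms: none
Why: Cross-metathesis of a terminal alkene with an acrylate partner is E-selective, and the trisubstituted electron-poor angelate alkene is a spectator.

Step 18
Reactants: 28 3β-hydroxy-9β-(triisopropylsilyloxy)-7αH,10βH-eremophil-11-en-8-one; 34 (2E,5R)-5-{[(Z)-2-methylbut-2-enoyl]oxy}hex-2-enoic acid
Product: 35 8-oxo-9β-(triisopropylsilyloxy)-7αH,10βH-eremophil-11-en-3α-yl (2E,5R)-5-{[(Z)-2-methylbut-2-enoyl]oxy}hex-2-enoate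
Conditions: PPh3, DIAD, toluene, 0 → 25 °C
Reagents that add atoms: none
Why: Mitsunobu esterification: the axial 3β-oxyphosphonium, strained by the 1,3-diaxial C14 methyl, is displaced by the carboxylate from the open α-side with inversion, giving the equatorial 3α-ester and correcting C3.

Step 19
Reactants: 35 8-oxo-9β-(triisopropylsilyloxy)-7αH,10βH-eremophil-11-en-3α-yl (2E,5R)-5-{[(Z)-2-methylbut-2-enoyl]oxy}hex-2-enoate
Product: 36 9β-hydroxy-8-oxo-7αH,10βH-eremophil-11-en-3α-yl (2E,5R)-5-{[(Z)-2-methylbut-2-enoyl]oxy}hex-2-enoate (CNP0210874.1)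
Conditions: Bu4NF, AcOH, THF, 0 °C
Reagents that add atoms: none
Why: Fluoride cleaves the silyl ether activated by the neighbouring ketone; acetic acid buffering guards against double-bond migration, ketol shift and ester cleavage.

## Compound list

1 | 2-[(Z)-but-2-en-2-yl]-4,4,5,5-tetramethyl-1,3,2-dioxaborolane | C/C=C(\C)B1OC(C)(C)C(C)(C)O1 | starting material
2 | lithium [(Z)-but-2-en-2-yl](chloromethyl)(pinacolato)borate | [Li+].C/C=C(\C)[B-]1(CCl)OC(C)(C)C(C)(C)O1 | intermediate
3 | 2-[(E)-2-methylbut-2-en-1-yl]-4,4,5,5-tetramethyl-1,3,2-dioxaborolane | C/C=C(\C)CB1OC(C)(C)C(C)(C)O1 | intermediate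
4 | 3-[(4-methoxybenzyl)oxy]propanal | O=CCCOCc1ccc(OC)cc1 | starting material
5 | 2-{[(3S,4R)-1-[(4-methoxybenzyl)oxy]-4,5-dimethylhex-5-en-3-yl]oxy}-4,4,5,5-tetramethyl-1,3,2-dioxaborolane | C=C(C)[C@@H](C)[C@@H](OB1OC(C)(C)C(C)(C)O1)CCOCc1ccc(OC)cc1 | intermediate
6 | (3S,4R)-1-[(4-methoxybenzyl)oxy]-4,5-dimethylhex-5-en-3-ol | C=C(C)[C@@H](C)[C@@H](O)CCOCc1ccc(OC)cc1 | intermediate
7 | tert-butyl{[(3S,4R)-1-[(4-methoxybenzyl)oxy]-4,5-dimethylhex-5-en-3-yl]oxy}dimethylsilane | C=C(C)[C@@H](C)[C@@H](O[Si](C)(C)C(C)(C)C)CCOCc1ccc(OC)cc1 | intermediate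
8 | 9-[(2RS,3R,4S)-4-(TBS-oxy)-6-(PMB-oxy)-2,3-dimethylhexyl]-9-borabicyclo[3.3.1]nonane | C(B1C2CCCC1CCC2)C(C)[C@@H](C)[C@@H](O[Si](C)(C)C(C)(C)C)CCOCc1ccc(OC)cc1 | intermediate
9 | (2RS,3R,4S)-4-(TBS-oxy)-6-(PMB-oxy)-2,3-dimethylhexan-1-ol | OCC(C)[C@@H](C)[C@@H](O[Si](C)(C)C(C)(C)C)CCOCc1ccc(OC)cc1 | intermediate
10 | (2RS,3R,4S)-4-(TBS-oxy)-6-(PMB-oxy)-2,3-dimethylhexanal | O=CC(C)[C@@H](C)[C@@H](O[Si](C)(C)C(C)(C)C)CCOCc1ccc(OC)cc1 | intermediate
11 | methyl vinyl ketone (but-3-en-2-one) | CC(=O)C=C | starting material
12 | 1-[(3R,4S)-4-(TBS-oxy)-6-(PMB-oxy)-2,3-dimethylhex-1-en-1-yl]pyrrolidine | C(=C(C)[C@@H](C)[C@@H](O[Si](C)(C)C(C)(C)C)CCOCc1ccc(OC)cc1)N1CCCC1 | intermediate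
13 | (2RS,3R,4S)-4-(TBS-oxy)-6-(PMB-oxy)-2,3-dimethyl-2-(3-oxobutyl)hexanal | O=CC(C)(CCC(C)=O)[C@@H](C)[C@@H](O[Si](C)(C)C(C)(C)C)CCOCc1ccc(OC)cc1 | intermediate
14 | 4-[(2R,3S)-3-(TBS-oxy)-5-(PMB-oxy)pentan-2-yl]-4-methylcyclohex-2-en-1-one (both ring epimers) | O=C1C=CC(C)(CC1)[C@@H](C)[C@@H](O[Si](C)(C)C(C)(C)C)CCOCc1ccc(OC)cc1 | intermediate
15 | {[4-[(2R,3S)-3-(TBS-oxy)-5-(PMB-oxy)pentan-2-yl]-4-methylcyclohexa-1,5-dien-1-yl]oxy}trimethylsilane | C[Si](C)(C)OC1=CCC(C)(C=C1)[C@@H](C)[C@@H](O[Si](C)(C)C(C)(C)C)CCOCc1ccc(OC)cc1 | intermediate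
16 | 4-[(2R,3S)-3-(TBS-oxy)-5-(PMB-oxy)pentan-2-yl]-4-methylcyclohexa-2,5-dien-1-one | O=C1C=CC(C)(C=C1)[C@@H](C)[C@@H](O[Si](C)(C)C(C)(C)C)CCOCc1ccc(OC)cc1 | intermediate
17 | 4-[(2R,3S)-3-(TBS-oxy)-5-hydroxypentan-2-yl]-4-methylcyclohexa-2,5-dien-1-one | O=C1C=CC(C)(C=C1)[C@@H](C)[C@@H](O[Si](C)(C)C(C)(C)C)CCO | intermediate
18 | 4-[(2R,3S)-3-(tert-butyldimethylsilyloxy)-5-iodopentan-2-yl]-4-methylcyclohexa-2,5-dien-1-one | O=C1C=CC(C)(C=C1)[C@@H](C)[C@@H](O[Si](C)(C)C(C)(C)C)CCI | intermediate
19 | (4aR,5R,6S,8aR)-6-(tert-butyldimethylsilyloxy)-4a,5-dimethyl-4a,5,6,7,8,8a-hexahydronaphthalen-2(1H)-one | O=C1C=C[C@@]2(C)[C@H](CC[C@H](O[Si](C)(C)C(C)(C)C)[C@@H]2C)C1 | intermediate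
20 | 3β-(TBS-oxy)-8-(TIPS-oxy)-10βH-11,12,13-trinoreremophila-6,8-diene | CC(C)[Si](C(C)C)(C(C)C)OC=1C=C[C@@]2(C)[C@H](CC[C@H](O[Si](C)(C)C(C)(C)C)[C@@H]2C)C=1 | intermediate
21 | 8β,9β-epoxy-3β-(TBS-oxy)-8α-(TIPS-oxy)-10βH-11,12,13-trinoreremophil-6-ene | CC(C)[Si](C(C)C)(C(C)C)O[C@]12C=C[C@@]3(C)[C@H](CC[C@H](O[Si](C)(C)C(C)(C)C)[C@@H]3C)[C@H]1O2 | intermediate
22 | 3β-(TBS-oxy)-9β-(TIPS-oxy)-10βH-11,12,13-trinoreremophil-6-en-8-one | O=C1C=C[C@@]2(C)[C@H](CC[C@H](O[Si](C)(C)C(C)(C)C)[C@@H]2C)[C@H]1O[Si](C(C)C)(C(C)C)C(C)C | intermediate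
23 | 7-iodo-3β-(TBS-oxy)-9β-(TIPS-oxy)-10βH-11,12,13-trinoreremophil-6-en-8-one | O=C1C(I)=C[C@@]2(C)[C@H](CC[C@H](O[Si](C)(C)C(C)(C)C)[C@@H]2C)[C@H]1O[Si](C(C)C)(C(C)C)C(C)C | intermediate
24 | 4,4,5,5-tetramethyl-2-(prop-1-en-2-yl)-1,3,2-dioxaborolane | C=C(C)B1OC(C)(C)C(C)(C)O1 | starting material
25 | 3β-(TBS-oxy)-9β-(TIPS-oxy)-10βH-eremophila-6,11-dien-8-one | O=C1C(C(C)=C)=C[C@@]2(C)[C@H](CC[C@H](O[Si](C)(C)C(C)(C)C)[C@@H]2C)[C@H]1O[Si](C(C)C)(C(C)C)C(C)C | intermediate
26 | lithium 3β-(TBS-oxy)-9β-(TIPS-oxy)-10βH-eremophila-7,11-dien-8-olate | C=C(C)C1C[C@@]2(C)[C@H](CC[C@H](O[Si](C)(C)C(C)(C)C)[C@@H]2C)[C@@H](O[Si](C(C)C)(C(C)C)C(C)C)C=1O[Li] | intermediate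
27 | 3β-(TBS-oxy)-9β-(TIPS-oxy)-7αH,10βH-eremophil-11-en-8-one | C=C(C)[C@H]1C[C@@]2(C)[C@H](CC[C@H](O[Si](C)(C)C(C)(C)C)[C@@H]2C)[C@@H](O[Si](C(C)C)(C(C)C)C(C)C)C1=O | intermediate
28 | 3β-hydroxy-9β-(TIPS-oxy)-7αH,10βH-eremophil-11-en-8-one | C=C(C)[C@H]1C[C@@]2(C)[C@H](CC[C@H](O)[C@@H]2C)[C@@H](O[Si](C(C)C)(C(C)C)C(C)C)C1=O | intermediate
29 | angelic acid [(Z)-2-methylbut-2-enoic acid] | C/C=C(/C)C(=O)O | starting material
30 | (R)-pent-4-en-2-ol | C=CC[C@@H](C)O | starting material
31 | (Z)-2-methylbut-2-enoic 2,4,6-trichlorobenzoic anhydride | C/C=C(/C)C(=O)OC(=O)c1c(Cl)cc(Cl)cc1Cl | intermediate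
32 | (R)-pent-4-en-2-yl (Z)-2-methylbut-2-enoate | C=CC[C@@H](C)OC(=O)/C(C)=C\C | intermediate
33 | acrylic acid | C=CC(=O)O | starting material
34 | (2E,5R)-5-{[(Z)-2-methylbut-2-enoyl]oxy}hex-2-enoic acid | OC(=O)/C=C/C[C@@H](C)OC(=O)/C(C)=C\C | intermediate
35 | 8-oxo-9β-(TIPS-oxy)-7αH,10βH-eremophil-11-en-3α-yl (2E,5R)-5-{[(Z)-2-methylbut-2-enoyl]oxy}hex-2-enoate | C=C(C)[C@H]1C[C@@]2(C)[C@H](CC[C@@H](OC(=O)/C=C/C[C@@H](C)OC(=O)/C(C)=C\C)[C@@H]2C)[C@@H](O[Si](C(C)C)(C(C)C)C(C)C)C1=O | intermediate
36 | 9β-hydroxy-8-oxo-7αH,10βH-eremophil-11-en-3α-yl (2E,5R)-5-{[(Z)-2-methylbut-2-enoyl]oxy}hex-2-enoate (CNP0210874.1) | C=C(C)[C@H]1C[C@@]2(C)[C@H](CC[C@@H](OC(=O)/C=C/C[C@@H](C)OC(=O)/C(C)=C\C)[C@@H]2C)[C@@H](O)C1=O | target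

## Step count and least certain steps

Total step count: 19. Longest linear sequence: 17 (steps 1–15, 18, 19); the side-chain acid is made in 2 steps (16, 17).

Step 10 (key step). What may go wrong: weak discrimination between the two enone arms, because the chair with the axial C4 methyl and twist-boat pathways onto the other arm may lie close in energy; premature hydrogen transfer to the uncyclised radical is a second loss. Fallback with catalyst control of the arm: it sets out from 17 and returns at 19. Oxidation of 17 (PhI(OAc)2, TEMPO) would give the aldehyde F1. Wittig reaction with Ph3P=CHOMe would give the enol ether F2, and mild acid hydrolysis the one-carbon-longer aldehyde F3. A diarylprolinol silyl ether catalyst would then form the enamine of F3, whose α-carbon (C1) adds to C10 in an intramolecular Michael reaction; the catalyst enantiomer is chosen to select the required arm, and the product is the 1-formyl decalin F4. Decarbonylation of F4 with RhCl(PPh3)3 (toluene, reflux) would lead back to 19.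

Step 18. What may go wrong: elimination toward the ring alkene from the axial oxyphosphonium (antiperiplanar hydrogens at C2 and C4), or slow activation of the hindered alcohol with a weakly acidic partner. Fallback that separates inversion from acylation: it sets out from 28 and returns at 35. Tf2O/pyridine at −20 °C would give the 3β-triflate F5. Displacement with Bu4N(NO2) and hydrolysis of the nitrite ester (nitrite inversion) would give the 3α-alcohol F6. Yamaguchi esterification of F6 with 34 would give 35.

Step 14. What may go wrong: protonation of the dienolate at the terminal carbon, which moves the double bond into conjugation, or protonation from the β-face, which gives the 7-epimer. Fallback that avoids a dienolate: it sets out from 22 and returns at 27, bypassing 23–26. Conjugate reduction of 22 with LiBH(s-Bu)3 and trapping with Me3SiCl would give the silyl enol ether F7. Palladium-catalysed α-alkenylation of F7 with 2-bromopropene through the tin enolate (PdCl2[P(o-tol)3]2, Bu3SnF, benzene, 80 °C) would form the C7–C11 bond directly.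

Step 2. What may go wrong: insufficient enantioselectivity with an unbranched aliphatic aldehyde, or erosion of the anti/syn ratio by an uncatalysed background reaction. Fallback by a different organometallic: it sets out from 4 and returns at 6. A catalytic asymmetric Nozaki–Hiyama–Kishi addition of (E)-1-bromo-2-methylbut-2-ene (CrCl2, Mn, Me3SiCl, chiral oxazoline–sulfonamide ligand, THF; then Bu4NF) is anti-selective through the E-allylchromium chair whatever the bromide geometry. It makes no new compound (F0).

## Further compounds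

F1 | step 10 | (3S,4R)-3-(tert-butyldimethylsilyloxy)-4-(1-methyl-4-oxocyclohexa-2,5-dien-1-yl)pentanal | O=C1C=CC(C)(C=C1)[C@@H](C)[C@@H](O[Si](C)(C)C(C)(C)C)CC=O
F2 | step 10 | 4-[(2R,3S)-3-(tert-butyldimethylsilyloxy)-6-methoxyhex-5-en-2-yl]-4-methylcyclohexa-2,5-dien-1-one (E/Z) | O=C1C=CC(C)(C=C1)[C@@H](C)[C@@H](O[Si](C)(C)C(C)(C)C)CC=COC
F3 | step 10 | (4S,5R)-4-(tert-butyldimethylsilyloxy)-5-(1-methyl-4-oxocyclohexa-2,5-dien-1-yl)hexanal | O=C1C=CC(C)(C=C1)[C@@H](C)[C@@H](O[Si](C)(C)C(C)(C)C)CCC=O
F4 | step 10 | 1-formyl derivative of 19 (both C1 epimers) | O=C1C=C[C@@]2(C)[C@H](C(C=O)C[C@H](O[Si](C)(C)C(C)(C)C)[C@@H]2C)C1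
F5 | step 18 | 8-oxo-9β-(triisopropylsilyloxy)-7αH,10βH-eremophil-11-en-3β-yl trifluoromethanesulfonate | C=C(C)[C@H]1C[C@@]2(C)[C@H](CC[C@H](OS(=O)(=O)C(F)(F)F)[C@@H]2C)[C@@H](O[Si](C(C)C)(C(C)C)C(C)C)C1=O
F6 | step 18 | 3α-hydroxy-9β-(triisopropylsilyloxy)-7αH,10βH-eremophil-11-en-8-one | C=C(C)[C@H]1C[C@@]2(C)[C@H](CC[C@@H](O)[C@@H]2C)[C@@H](O[Si](C(C)C)(C(C)C)C(C)C)C1=O
F7 | step 14 | 3β-(tert-butyldimethylsilyloxy)-9β-(triisopropylsilyloxy)-8-(trimethylsilyloxy)-10βH-11,12,13-trinoreremophil-7-ene | C[Si](C)(C)OC1=CC[C@@]2(C)[C@H](CC[C@H](O[Si](C)(C)C(C)(C)C)[C@@H]2C)[C@H]1O[Si](C(C)C)(C(C)C)C(C)C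
F0 | step 2 | none | none
A1 | alternative 1 | 3,3-dimethoxy-5,6-dimethyl-2-vinylbicyclo[2.2.2]oct-5-en-2-ol (vinyl syn to the C5=C6 bridge) | C=C[C@]1(O)C(OC)(OC)[C@H]2CC[C@@H]1C(C)=C2C
A2 | alternative 1 | cis-1,1-dimethoxy-4a,5-dimethyl-3,4,4a,7,8,8a-hexahydronaphthalen-2(1H)-one | O=C1CC[C@@]2(C)[C@H](CCC=C2C)C1(OC)OC
A3 | alternative 2 | (7E)-9-(tert-butyldimethylsilyloxy)-7,8-dimethyl-5-(prop-1-en-2-yl)deca-1,7,9-trien-3-one (C5 as C7 of A4) | C=CC(=O)C[C@@H](C(C)=C)C/C(C)=C(C)/C(O[Si](C)(C)C(C)(C)C)=C
A4 | alternative 2 | 3-(tert-butyldimethylsilyloxy)-10βH-eremophila-3,11-dien-9-one | C=C(C)[C@H]1C[C@@]2(C)[C@H](CCC(O[Si](C)(C)C(C)(C)C)=C2C)C(=O)C1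
A5 | alternative 3 | 2-[4-(tert-butyldimethylsilyloxy)-2,3-dimethyl-2-(3-methylbut-2-en-1-yl)cyclohexyl]acetaldehyde (ring configuration as in A6) | CC(C)=CC[C@@]1(C)[C@@H](CC=O)CC[C@@H](O[Si](C)(C)C(C)(C)C)[C@@H]1C
A6 | alternative 3 | 3α-(tert-butyldimethylsilyloxy)-10βH-eremophil-11-en-8α-ol | C=C(C)[C@H]1C[C@@]2(C)[C@H](CC[C@@H](O[Si](C)(C)C(C)(C)C)[C@@H]2C)C[C@@H]1O
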